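**Plan**
Retrosynthesis: the C-15 acid is freed from a benzyl ester and the 2-OAc/3-OH/19-CHO array comes from a 3-oxo-19-al. Ring A comes from a seven-membered 2,3-epoxy ketone (C-3–C-4 bond made, C-3–C-19 bond broken). That ring comes from ring-closing metathesis at C-19=C-4, C-10 from two enolate alkylations, and C-9–C-11 from an alkyllithium addition.
Forward: ring B is the carvone ring; C-10 is quaternised, the side chain is joined at C-9 with shift of the double bond to C-7, the seven-membered ring C-1/C-2/C-3/C-19/C-4/C-5/C-10 is closed on ring B, and its contraction gives ring A.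
Feature used: in ring A, C-4 carries a methyl and a formyl group beside the C-3 oxygen. This is the 2-formyl-2-methyl ketone pattern that an α,β-epoxy ketone gives when its acyl carbon shifts, so C-19 can begin as a ring atom.
Stereochemistry: C-5 from (S)-carvone; C-10 by allylation anti to the isopropenyl group; C-9 by palladium-delivered hydride anti to a carbonate; C-13 from (R)-citronellol.
C-4 comes from the oxirane (placed syn to a C-3 hydroxyl set by CBS reduction) with inversion in the shift; C-2 is the equatorial acetate; C-3 is set by hydride delivery from the C-19 oxygen.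

Key step: step 17

Naming note: locants are labdane numbers; the ring carbon that is later expelled as the formyl carbon is called C-19 from the start; α is the face of ring B that carries the C-10 methyl.

Step 1
Reactants: 1 (R)-citronellol
Product: 2 (R)-citronellol tert-butyldimethylsilyl ether
Conditions: TBSCl, imidazole, DMF, 0 °C to rt
Reagents that add atoms: tert-butyldimethylsilyl chloride, CC(C)(C)[Si](C)(C)Cl
Why: Silyl ether protection of the primary alcohol should mask the future C-15 carboxyl through the organolithium stage.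

Step 2
Reactants: 2 (R)-citronellol tert-butyldimethylsilyl ether
Product: 3 (4R)-6-(tert-butyldimethylsilyloxy)-4-methylhexanoic acid
Conditions: RuCl3·xH2O (2 mol %), NaIO4, CCl4–MeCN–H2O, rt
Reagents that add atoms: sodium periodate, [Na+].[O-]I(=O)(=O)=O; water, O
Why: Oxidative cleavage of the trisubstituted alkene by ruthenium tetroxide made in the flask should give the acid with loss of acetone and leave the remote stereocentre untouched.

Step 3
Reactants: 3 (4R)-6-(tert-butyldimethylsilyloxy)-4-methylhexanoic acid
Product: 4 (3S)-1-(tert-butyldimethylsilyloxy)-5-iodo-3-methylpentane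
Conditions: PhI(OAc)2, I2, cyclohexane, hν (tungsten lamp), reflux
Reagents that add atoms: iodine, II
Why: Radical iododecarboxylation (Hunsdiecker-type, through an acyl hypoiodite) should shorten the chain by one carbon to the primary iodide without touching the stereocentre, whose descriptor changes only through priority.

Step 4
Reactants: 5 (S)-carvone
Product: 6 (5S)-6-methylcarvone (both C-6 epimers)
Conditions: LiN(i-Pr)2, THF, −78 °C; then MeI, −78 to 0 °C
Reagents that add atoms: iodomethane, CI
Why: Kinetic deprotonation at the α' carbon and enolate alkylation should introduce the future C-20 methyl; the new centre need not be controlled because it is planarised again in step 5.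

Step 5
Reactants: 6 (5S)-6-methylcarvone (both C-6 epimers)
Product: 7 (5R,6R)-6-allyl-6-methylcarvone
Conditions: LiN(i-Pr)2, THF–DMPU, −78 °C; then allyl bromide, −78 °C to rt
Reagents that add atoms: allyl bromide, C=CCBr
Why: A second α'-enolate alkylation should create quaternary C-10, the allyl group entering anti to the neighbouring isopropenyl group so that the C-10 methyl is cis and the C-1 chain trans to it.

Step 6
Reactants: 4 (3S)-1-(tert-butyldimethylsilyloxy)-5-iodo-3-methylpentane; 7 (5R,6R)-6-allyl-6-methylcarvone
Product: 10 tertiary allylic methyl carbonate (9α-carbonate and 9β side chain), via organolithium 8 (not isolated), via lithium alkoxide 9 (not isolated)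
Conditions: 4, t-BuLi (2.1 equiv), Et2O–pentane, −78 °C; then 7, THF, −78 °C; then ClCO2Me, −78 to 0 °C
Reagents that add atoms: methyl chloroformate, COC(=O)Cl
Why: Iodine–lithium exchange and 1,2-addition of the primary alkyllithium to the enone carbonyl, expected from the β face opposite the pseudoaxial C-10 methyl, followed by acylation of the tertiary alkoxide, should place the carbonate on the α face.

Step 7
Reactants: 10 tertiary allylic methyl carbonate
Product: 11 ring-B triene (7-ene, 9α side chain, 9β-H)
Conditions: Pd(OAc)2 (5 mol %), n-Bu3P (20 mol %), HCO2NH4, 1,4-dioxane, 80 °C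
Reagents that add atoms: none
Why: In this formate hydrogenolysis of an allylic carbonate (Tsuji–Trost type), zerovalent palladium should ionise the carbonate with inversion and the formate-derived Pd–H should deliver hydride to the more substituted allyl terminus C-9 on the palladium-bearing β face, which sets H-9 β, the side chain α and the double bond at C-7/C-8.

Step 8
Reactants: 11 ring-B triene
Product: 12 primary alcohol (C-3 hydroxyl)
Conditions: Sia2BH, THF, 0 °C; then 30 % H2O2, 3 M NaOH, 0 °C to rt
Reagents that add atoms: hydrogen peroxide, OO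
Why: Anti-Markovnikov hydroboration–oxidation with the bulky disiamylborane should select the monosubstituted allyl alkene over the 1,1-disubstituted and trisubstituted ones.

Step 9
Reactants: 12 primary alcohol
Product: 13 C-3 aldehyde
Conditions: Dess–Martin periodinane, NaHCO3, CH2Cl2, rt
Reagents that add atoms: none
Why: Dess–Martin oxidation should give the aldehyde without affecting the silyl ether or the alkenes.

Step 10
Reactants: 13 C-3 aldehyde
Product: 14 vinyl carbinol (both C-3 epimers)
Conditions: CH2=CHMgBr, THF, −78 °C; aq. NH4Cl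
Reagents that add atoms: vinylmagnesium bromide, C=C[Mg]Br
Why: Grignard addition to the aldehyde brings in C-19; the carbinol centre is not controlled because it is oxidised in step 12.

Step 11
Reactants: 14 vinyl carbinol (both C-3 epimers)
Product: 15 seven-membered allylic alcohol (both C-3 epimers)
Conditions: second-generation Grubbs catalyst (5 mol %), CH2Cl2 (0.005 M), 40 °C
Reagents that add atoms: none
Why: Ring-closing metathesis between the vinyl carbinol and the isopropenyl group should close the trans-fused seven-membered ring by forming the C-19=C-4 double bond, the trisubstituted C-7 alkene being inert.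

Step 12
Reactants: 15 seven-membered allylic alcohol (both C-3 epimers)
Product: 16 cycloheptenone acid
Conditions: CrO3, H2SO4, H2O, acetone (Jones reagent), 0 °C to rt
Reagents that add atoms: chromium trioxide, O=[Cr](=O)=O; water, O
Why: Jones oxidation should turn both allylic alcohol epimers into one enone and, in the same acidic medium, cleave the silyl ether and oxidise C-15 to the carboxylic acid.

Step 13
Reactants: 16 cycloheptenone acid
Product: 17 benzyl ester of 16
Conditions: BnBr, K2CO3, DMF, rt
Reagents that add atoms: benzyl bromide, BrCc1ccccc1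
Why: Carboxylate O-alkylation gives an ester that tolerates boranes and Lewis acid and can be removed at the end without base, which the acetate and the β-hydroxy aldehyde would not survive.

Step 14
Reactants: 17 benzyl ester of 16
Product: 18 (3R)-allylic alcohol (3α-hydroxyl)
Conditions: (S)-2-methyl-CBS-oxazaborolidine (20 mol %), catecholborane, toluene, −78 °C
Reagents that add atoms: none
Why: Corey–Bakshi–Shibata reduction under reagent control, with the alkenyl flank as the large group, should give the (3R)-alcohol with the hydroxyl on the α face and leave the ester alone.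

Step 15
Reactants: 18 (3R)-allylic alcohol
Product: 19 19α,4α-epoxy-3α-alcohol
Conditions: VO(acac)2 (3 mol %), t-BuOOH, CH2Cl2, 0 °C to rt
Reagents that add atoms: tert-butyl hydroperoxide, CC(C)(C)OO
Why: Vanadium-catalysed hydroxyl-directed epoxidation should deliver oxygen syn to the C-3 hydroxyl, onto the α face that undirected reagents avoid, and should not touch the isolated C-7 alkene.

Step 16
Reactants: 19 19α,4α-epoxy-3α-alcohol
Product: 20 19α,4α-epoxy-3-ketone
Conditions: Dess–Martin periodinane, NaHCO3, CH2Cl2, 0 °C to rt
Reagents that add atoms: none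
Why: Dess–Martin oxidation under buffered conditions should give the α,β-epoxy ketone without opening the oxirane.

Step 17
Reactants: 20 19α,4α-epoxy-3-ketone
Product: 21 3-oxo-19-al (ring A, 4β-methyl and 4α-formyl)
Conditions: BF3·OEt2 (0.3 equiv), CH2Cl2, −78 to −20 °C
Reagents that add atoms: none
Why: BF3 binds the oxirane oxygen, the tertiary C-4–O bond remote from the carbonyl lengthens, and the C-3 acyl carbon shifts from C-19 to C-4 in a concerted 1,2-acyl migration, after which C-19 collapses to the formyl group. The closest known reaction type is the Lewis-acid rearrangement of 2,3-epoxycycloalkanones to ring-contracted 2-formylcycloalkanones (isophorone oxide to 2-formyl-2,4,4-trimethylcyclopentanone). Ring A is closed by this 1,2-shift: the C-3–C-4 bond forms as the C-3–C-19 bond breaks, so the seven-membered ring contracts to the six-membered one and C-19 becomes exocyclic. The only new stereocentre, quaternary C-4, is fixed by the oxirane configuration, because the acyl carbon enters anti to the departing oxygen (inversion), which leaves the methyl β and puts the formyl group on the α face where the oxygen was. The step needs acyl shift in preference to hydride shift or fluoride capture and must leave the C-7 alkene and the benzyl ester alone; the high migratory aptitude of the acyl group, the methyl-stabilised tertiary terminus, the non-nucleophilic medium and the low temperature should secure this.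

Step 18
Reactants: 21 3-oxo-19-al
Product: 23 2β-acetoxy-3-oxo-19-al, via silyl enol ether 22 (not isolated)
Conditions: TMSOTf, Et3N, CH2Cl2, −78 to 0 °C; then Pb(OAc)4, CH2Cl2, −20 °C
Reagents that add atoms: lead tetraacetate, CC(=O)O[Pb](OC(C)=O)(OC(C)=O)OC(C)=O
Why: Soft enolisation can only go toward C-2, and lead tetraacetate acetoxylation of the silyl enol ether (Rubottom-type) should give the equatorial 2β-acetate, which is both the product of attack opposite the axial formyl and C-10 methyl groups and the more stable epimer at this enolisable position.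

Step 19
Reactants: 23 2β-acetoxy-3-oxo-19-al
Product: 24 2β-acetoxy-3β,19-diol
Conditions: Me4NBH(OAc)3, MeCN–AcOH (1:1), −20 °C to rt
Reagents that add atoms: none
Why: In this Evans–Saksena reduction the triacetoxyborohydride should reduce the aldehyde first, and the C-19 alkoxyborohydride should then deliver hydride intramolecularly to the α face of the C-3 ketone, giving the axial 3β-alcohol cis to the acetate.

Step 20
Reactants: 24 2β-acetoxy-3β,19-diol
Product: 25 benzyl ester of the target
Conditions: TEMPO (10 mol %), PhI(OAc)2, CH2Cl2, rt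
Reagents that add atoms: none
Why: Oxoammonium (TEMPO) oxidation is selective for the primary alcohol and should restore the C-19 aldehyde while the hindered axial secondary alcohol remains.

Step 21
Reactants: 25 benzyl ester of the target
Product: 26 target acid (2S,3R,4S,5S,9R,10S,13R)
Conditions: H2 (1 atm), Pd/C (10 % palladium on carbon), EtOAc, rt
Reagents that add atoms: none
Why: Hydrogenolysis of the benzyl ester under neutral conditions should free the acid without touching the acetate, the β-hydroxy aldehyde or the hindered trisubstituted alkene.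

**Compound list**
1 | (R)-citronellol, (3R)-3,7-dimethyloct-6-en-1-ol | OCC[C@H](C)CCC=C(C)C | starting material
2 | (R)-citronellol tert-butyldimethylsilyl ether | CC(C)=CCC[C@@H](C)CCO[Si](C)(C)C(C)(C)C | intermediate
3 | (4R)-6-(tert-butyldimethylsilyloxy)-4-methylhexanoic acid | OC(=O)CC[C@@H](C)CCO[Si](C)(C)C(C)(C)C | intermediate
4 | (3S)-1-(tert-butyldimethylsilyloxy)-5-iodo-3-methylpentane | ICC[C@@H](C)CCO[Si](C)(C)C(C)(C)C | intermediate
5 | (S)-carvone | CC1=CC[C@@H](CC1=O)C(C)=C | starting material
6 | (5S)-6-methylcarvone, both C-6 epimers | CC1=CC[C@@H](C(C)C1=O)C(C)=C | intermediate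
7 | (5R,6R)-6-allyl-6-methylcarvone; allyl trans and methyl cis to the isopropenyl group | C=CC[C@@]1(C)C(=O)C(C)=CC[C@@H]1C(C)=C | intermediate
8 | organolithium from 4 | [Li]CC[C@@H](C)CCO[Si](C)(C)C(C)(C)C | intermediate
9 | lithium alkoxide of the 1,2-adduct (9α-O, 9β side chain) | C=CC[C@@]1(C)[C@@]([O-])(CC[C@@H](C)CCO[Si](C)(C)C(C)(C)C)C(C)=CC[C@@H]1C(C)=C.[Li+] | intermediate
10 | tertiary allylic methyl carbonate (9α-OCO2Me, 9β side chain) | C=CC[C@@]1(C)[C@@](OC(=O)OC)(CC[C@@H](C)CCO[Si](C)(C)C(C)(C)C)C(C)=CC[C@@H]1C(C)=C | intermediate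
11 | ring-B triene: cyclohex-7-ene with 8-methyl, 9α side chain (13R, 15-OTBS), 9β-H, 10α-methyl, 10β-allyl, 5α-isopropenyl | C=CC[C@@]1(C)[C@H](CC[C@@H](C)CCO[Si](C)(C)C(C)(C)C)C(C)=CC[C@@H]1C(C)=C | intermediate
12 | primary alcohol: 11 with the allyl group turned into a 3-hydroxypropyl chain | OCCC[C@@]1(C)[C@H](CC[C@@H](C)CCO[Si](C)(C)C(C)(C)C)C(C)=CC[C@@H]1C(C)=C | intermediate
13 | C-3 aldehyde | O=CCC[C@@]1(C)[C@H](CC[C@@H](C)CCO[Si](C)(C)C(C)(C)C)C(C)=CC[C@@H]1C(C)=C | intermediate
14 | vinyl carbinol, both C-3 epimers | C=CC(O)CC[C@@]1(C)[C@H](CC[C@@H](C)CCO[Si](C)(C)C(C)(C)C)C(C)=CC[C@@H]1C(C)=C | intermediate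
15 | seven-membered allylic alcohol: trans-fused bicyclo[5.4.0]undecadiene with 19(4)- and 7-double bonds, 3-OH (both epimers), 15-OTBS | OC1CC[C@@]2(C)[C@H](CC[C@@H](C)CCO[Si](C)(C)C(C)(C)C)C(C)=CC[C@@H]2C(C)=C1 | intermediate
16 | cycloheptenone acid: 3-oxo-19(4),7-diene-15-oic acid | O=C1CC[C@@]2(C)[C@H](CC[C@@H](C)CC(=O)O)C(C)=CC[C@@H]2C(C)=C1 | intermediate
17 | benzyl ester of 16 | O=C1CC[C@@]2(C)[C@H](CC[C@@H](C)CC(=O)OCc3ccccc3)C(C)=CC[C@@H]2C(C)=C1 | intermediate
18 | (3R)-allylic alcohol, 3α-hydroxyl | O[C@@H]1CC[C@@]2(C)[C@H](CC[C@@H](C)CC(=O)OCc3ccccc3)C(C)=CC[C@@H]2C(C)=C1 | intermediate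
19 | 19α,4α-epoxy-3α-alcohol (oxirane syn to the hydroxyl, trans to H-5) | O[C@@H]1CC[C@@]2(C)[C@H](CC[C@@H](C)CC(=O)OCc3ccccc3)C(C)=CC[C@@H]2[C@]4(C)O[C@H]14 | intermediate
20 | 19α,4α-epoxy-3-ketone | O=C1CC[C@@]2(C)[C@H](CC[C@@H](C)CC(=O)OCc3ccccc3)C(C)=CC[C@@H]2[C@]4(C)O[C@H]14 | intermediate
21 | 3-oxo-19-al with ring A formed; 4β-methyl, 4α-formyl | O=C1CC[C@@]2(C)[C@H](CC[C@@H](C)CC(=O)OCc3ccccc3)C(C)=CC[C@@H]2[C@]1(C)C=O | intermediate
22 | trimethylsilyl enol ether (2-ene) of 21 | C[Si](C)(C)OC1=CC[C@@]2(C)[C@H](CC[C@@H](C)CC(=O)OCc3ccccc3)C(C)=CC[C@@H]2[C@]1(C)C=O | intermediate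
23 | 2β-acetoxy-3-oxo-19-al | CC(=O)O[C@H]1C[C@@]2(C)[C@H](CC[C@@H](C)CC(=O)OCc3ccccc3)C(C)=CC[C@@H]2[C@](C)(C=O)C1=O | intermediate
24 | 2β-acetoxy-3β,19-diol | CC(=O)O[C@H]1C[C@@]2(C)[C@H](CC[C@@H](C)CC(=O)OCc3ccccc3)C(C)=CC[C@@H]2[C@](C)(CO)[C@H]1O | intermediate
25 | benzyl ester of the target | CC(=O)O[C@H]1C[C@@]2(C)[C@H](CC[C@@H](C)CC(=O)OCc3ccccc3)C(C)=CC[C@@H]2[C@](C)(C=O)[C@H]1O | intermediate
26 | target: 2-acetoxy-3-hydroxy-19-oxolabd-7-en-15-oic acid, 2S,3R,4S,5S,9R,10S,13R | CC(=O)O[C@H]1C[C@@]2(C)[C@H](CC[C@@H](C)CC(=O)O)C(C)=CC[C@@H]2[C@](C)(C=O)[C@H]1O | target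

**Count**
Total steps: 21. Longest linear sequence: 19 steps (from 1 through steps 1–3 and 6–21); 18 steps from 5.

**Steps most likely to fail**

Step 7. The hydride may be transferred to C-7 instead of C-9 (which would give the 8,9-alkene), facial fidelity may be lost if the π-allyl complex equilibrates, or the complex may lose a β-hydrogen to give a triene. Fallback, setting out from 7: organolithium 8 is added as in step 6 but the adduct is quenched with aqueous NH4Cl to the tertiary allylic alcohol F1. Pyridinium chlorochromate, C5H5NH[CrO3Cl], in CH2Cl2 then moves the oxygen to C-7 and the double bond to C-8/C-9 (oxidative 1,3-transposition) to give the β-alkyl enone F2. Li in liquid NH3–THF at −78 °C should add H-9 by axial protonation on the β face, and the regiodefined lithium enolate is trapped with PhNTf2 as the enol triflate F3. Pd(OAc)2, PPh3, HCO2H and n-Bu3N in DMF remove the triflate and the route is rejoined at 11.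

Step 17. A hydride shift to the 1,2-dicarbonyl compound, fluoride capture of the cation, or interception by the C-7 alkene may compete with the acyl shift. Fallback, setting out from 19: the hydroxyl is silylated with TBSOTf and 2,6-lutidine to the epoxy silyl ether F7. MeAl(OC6H2-2,6-t-Bu2-4-Br)2 (20 mol %) in CH2Cl2 at −78 °C should then promote the epoxy silyl ether rearrangement in which the siloxy-bearing C-3 migrates from C-19 to C-4 anti to the oxirane oxygen, giving the ring-contracted siloxy aldehyde F8 with the same C-4 configuration. HF·pyridine gives the hydroxy aldehyde F9, and Dess–Martin oxidation returns to the route at 21.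

Step 14. Discrimination between the alkenyl and the methylene flank of the cycloheptenone may be poor, which would put the hydroxyl and then the oxirane on the wrong face. Fallback, setting out from 17: NaBH4 with CeCl3·7H2O in MeOH at −78 °C (Luche reduction) gives the allylic alcohols as both C-3 epimers F4, which are separated; the 3α-epimer is 18. The 3β-epimer is inverted by a Mitsunobu reaction with chloroacetic acid, PPh3 and diisopropyl azodicarboxylate to the chloroacetate F5 of 18, and thiourea with NaHCO3 in EtOH removes the chloroacetyl group under conditions that spare the benzyl ester. The route is rejoined at 18.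

**Further compounds**
F1 | step 7 | tertiary allylic alcohol, protonated form of 9 | C=CC[C@@]1(C)[C@@](O)(CC[C@@H](C)CCO[Si](C)(C)C(C)(C)C)C(C)=CC[C@@H]1C(C)=C
F2 | step 7 | transposed enone: 7-oxo-8-ene with the side chain on C-9 | C=CC[C@@]1(C)C(CC[C@@H](C)CCO[Si](C)(C)C(C)(C)C)=C(C)C(=O)C[C@@H]1C(C)=C
F3 | step 7 | enol triflate: 7-triflyloxy-7-ene, 9β-H | C=CC[C@@]1(C)[C@H](CC[C@@H](C)CCO[Si](C)(C)C(C)(C)C)C(C)=C(OS(=O)(=O)C(F)(F)F)C[C@@H]1C(C)=C
F4 | step 14 | allylic alcohols, both C-3 epimers (18 and its 3β-epimer) | OC1CC[C@@]2(C)[C@H](CC[C@@H](C)CC(=O)OCc3ccccc3)C(C)=CC[C@@H]2C(C)=C1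
F5 | step 14 | chloroacetate of 18 | ClCC(=O)O[C@@H]1CC[C@@]2(C)[C@H](CC[C@@H](C)CC(=O)OCc3ccccc3)C(C)=CC[C@@H]2C(C)=C1
F7 | step 17 | tert-butyldimethylsilyl ether of 19 | CC(C)(C)[Si](C)(C)O[C@@H]1CC[C@@]2(C)[C@H](CC[C@@H](C)CC(=O)OCc3ccccc3)C(C)=CC[C@@H]2[C@]4(C)O[C@H]14
F8 | step 17 | ring-contracted 3α-siloxy-19-al | CC(C)(C)[Si](C)(C)O[C@@H]1CC[C@@]2(C)[C@H](CC[C@@H](C)CC(=O)OCc3ccccc3)C(C)=CC[C@@H]2[C@]1(C)C=O
F9 | step 17 | 3α-hydroxy-19-al | O[C@@H]1CC[C@@]2(C)[C@H](CC[C@@H](C)CC(=O)OCc3ccccc3)C(C)=CC[C@@H]2[C@]1(C)C=O
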